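**Retrosynthetic overview**
1. The oxepane, the only ring, is closed last: acid-catalysed 7-endo opening of an (R,R)-trisubstituted epoxide by the allylic CH2OH; the epoxide comes from Shi epoxidation of an acyclic trienone triol.
2. The γ-hydroxy enone comes from a Weinreb amide and (E)-LiCH=CH–CMe2OLi (made from 2-methylbut-3-yn-2-ol).
3. The exocyclic (E)-olefin comes from B-alkyl Suzuki coupling of (Z)-2-iodobut-2-ene-1,4-diol with the borane of a terminal diene.
4. Key C–C bond, CH(CH3)–CH2 next to the carbonyl: the carbonyl α-carbon acts as the electrophile (tert-butyl (S)-lactate triflate) toward an alkyl zincate; SN2 inversion sets the methyl-bearing stereocentre.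
5. The E-trisubstituted diene comes from Negishi carboalumination and vinylation of 5-chloropent-1-yne.

Assumption: tert-butyl (S)-lactate (≥98% ee) and the D-fructose-derived Shi ketone are bought; each step ends with a standard aqueous work-up and chromatography unless a quench is named.

**Route**

Step 1
Reactants: 1 5-chloropent-1-yne; 2 bromoethene (vinyl bromide)
Product: 4 (E)-7-chloro-4-methylhepta-1,3-diene, via alkenylalane 3 (not isolated)
Conditions: AlMe3 (2 equiv), Cp2ZrCl2 (20 mol%), CH2Cl2, 0 °C → rt; then 2 (3 equiv), Pd(PPh3)4 (3 mol%), ZnCl2 (20 mol%), THF, rt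
Reagents that add atoms: trimethylaluminium C[Al](C)C
Why: Negishi zirconium-catalysed carboalumination adds methyl and aluminium syn across the terminal alkyne (methyl on the internal carbon) and the palladium-catalysed Negishi coupling of the alkenylalane proceeds with retention, so the trisubstituted olefin is E, while the alkyl chloride is inert to both metals.

Step 2
Reactants: 5 tert-butyl (S)-lactate
Product: 6 tert-butyl (S)-2-{[(trifluoromethyl)sulfonyl]oxy}propanoate
Conditions: Tf2O (1.1 equiv), 2,6-lutidine (1.2 equiv), CH2Cl2, −78 → 0 °C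
Reagents that add atoms: trifluoromethanesulfonic anhydride O=S(=O)(OS(=O)(=O)C(F)(F)F)C(F)(F)F
Why: O-sulfonylation of the secondary alcohol leaves the stereocentre untouched and turns the carbon α to the ester into an electrophile.

Step 3
Reactants: 4 (E)-7-chloro-4-methylhepta-1,3-diene; 6 tert-butyl (S)-2-{[(trifluoromethyl)sulfonyl]oxy}propanoate
Product: 8 tert-butyl (2S,6E)-2,6-dimethylnona-6,8-dienoate, via Grignard reagent 7 (not isolated)
Conditions: 4, Mg turnings, THF, reflux; the solution of 7 (1.4 equiv) added slowly to 6 and ZnCl2 (10 mol%), THF, 0 °C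
Reagents that add atoms: none
Why: Zinc-catalysed sp3–sp3 cross-coupling of an α-hydroxy ester triflate with a Grignard reagent, in which the triorganozincate formed in the flask displaces triflate by SN2 with clean inversion, so the (S)-lactate gives the (S)-2-methyl ester (the configuration of the ketone α-centre of the target) and the bulky tert-butyl ester suppresses carbonyl addition.

Step 4
Reactants: 8 tert-butyl (2S,6E)-2,6-dimethylnona-6,8-dienoate
Product: 11 (2S,6E)-N-methoxy-N,2,6-trimethylnona-6,8-dienamide, via silyl ester 9 (not isolated), via acid chloride 10 (not isolated)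
Conditions: Me3SiOTf (1.5 equiv), 2,6-lutidine (2 equiv), CH2Cl2, 0 °C; then (COCl)2 (1.3 equiv), DMF (cat.), 0 °C → rt, volatiles removed; then MeNHOMe·HCl (1.5 equiv), pyridine (4 equiv), CH2Cl2, 0 °C → rt
Reagents that add atoms: N,O-dimethylhydroxylamine hydrochloride CNOC.Cl
Why: Silyl-triflate cleavage of the tert-butyl ester (loss of isobutene) under buffered, non-protic conditions spares the acid-sensitive diene, the silyl ester is converted by oxalyl chloride into the acid chloride under neutral conditions, and Weinreb amidation with pyridine at 0 °C does not enolise the α-centre.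

Step 5
Reactants: 12 but-2-yne-1,4-diol
Product: 14 (Z)-2-iodobut-2-ene-1,4-diol, via cyclic alkenylalanate 13 (not isolated)
Conditions: NaAlH2(OCH2CH2OMe)2 (Red-Al), THF, 0 °C → rt; then I2, THF, −78 °C → rt; aqueous work-up
Reagents that add atoms: iodine II
Why: Alkoxide-directed trans-hydroalumination of the propargylic alcohol holds aluminium cis to the chelating CH2O group in a five-membered alanate, and iodinolysis of the C–Al bond with retention gives only the Z vinyl iodide.

Step 6
Reactants: 11 (2S,6E)-N-methoxy-N,2,6-trimethylnona-6,8-dienamide; 14 (Z)-2-iodobut-2-ene-1,4-diol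
Product: 16 (2S,6E,10E)-12-hydroxy-10-(hydroxymethyl)-N-methoxy-N,2,6-trimethyldodeca-6,10-dienamide, via alkylborane 15 (not isolated)
Conditions: 9-BBN (1.1 equiv), THF, 0 °C → rt; then 14 (1.2 equiv), PdCl2(dppf) (5 mol%), AsPh3 (5 mol%), Cs2CO3 (3 equiv), DMF–H2O, rt
Reagents that add atoms: none
Why: 9-BBN hydroborates only the terminal CH2 of the diene (anti-Markovnikov, trisubstituted olefin untouched) and the B-alkyl Suzuki–Miyaura coupling replaces iodine with retention, which fixes the chain cis to the CH=CH2OH carbon's CH2OH and so gives the E allylic-diol olefin.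

Step 7
Reactants: 17 2-methylbut-3-yn-2-ol; 18 tributyltin hydride
Product: 19 (E)-2-methyl-4-(tributylstannyl)but-3-en-2-ol
Conditions: PdCl2(PPh3)2 (2 mol%), THF, 0 °C → rt
Reagents that add atoms: none
Why: Palladium-catalysed syn-hydrostannation puts tin on the terminal carbon, away from the bulky tertiary carbinol, and gives the E vinylstannane.

Step 8
Reactants: 19 (E)-2-methyl-4-(tributylstannyl)but-3-en-2-ol; 16 (2S,6E,10E)-12-hydroxy-10-(hydroxymethyl)-N-methoxy-N,2,6-trimethyldodeca-6,10-dienamide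
Product: 21 (3E,6S,10E,14E)-2,16-dihydroxy-14-(hydroxymethyl)-2,6,10-trimethylhexadeca-3,10,14-trien-5-one, via dilithio reagent 20 (not isolated)
Conditions: 19 (1.6 equiv), n-BuLi (3.2 equiv), THF, −78 → −40 °C; 16 pre-treated with LiN(SiMe3)2 (2.1 equiv), THF, −78 °C; combined, −78 → −30 °C; AcOH quench at −78 °C
Reagents that add atoms: none
Why: Tin–lithium exchange with retention gives the E alkenyllithium, which adds once to the Weinreb amide (stable chelated tetrahedral intermediate, Weinreb ketone synthesis) to give the E enone without disturbing the α-stereocentre, the two hydroxyls being masked as lithium alkoxides.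

Step 9
Reactants: 21 (3E,6S,10E,14E)-2,16-dihydroxy-14-(hydroxymethyl)-2,6,10-trimethylhexadeca-3,10,14-trien-5-one
Product: 22 (3E,6S,10R,11R,14E)-10,11-epoxy-2,16-dihydroxy-14-(hydroxymethyl)-2,6,10-trimethylhexadeca-3,14-dien-5-one
Conditions: Shi ketone from D-fructose (1,2:4,5-di-O-isopropylidene-β-D-erythro-2,3-hexodiulo-2,6-pyranose, 30 mol%), KHSO5 (as the triple salt 2KHSO5·KHSO4·K2SO4, 1.4 equiv), K2CO3, Bu4NHSO4 (cat.), MeCN–CH2(OMe)2 / aq. Na2B4O7 buffer (pH about 10.5), −5 → 0 °C
Reagents that add atoms: potassium peroxymonosulfate [K+].[O-]S(=O)(=O)OO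
Why: Shi asymmetric epoxidation, in which the chiral dioxirane attacks the electron-rich trialkyl-substituted E olefin through the spiro transition state to give the (R,R)-epoxide, while the olefin carrying two CH2OH groups and the enone olefin are electron-poor and react far more slowly.

Step 10
Reactants: 22 (3E,6S,10R,11R,14E)-10,11-epoxy-2,16-dihydroxy-14-(hydroxymethyl)-2,6,10-trimethylhexadeca-3,14-dien-5-one
Product: 23 (3E,6S)-2-hydroxy-9-[(2S,3R,6E)-3-hydroxy-6-(2-hydroxyethylidene)-2-methyloxepan-2-yl]-2,6-dimethylnon-3-en-5-one (CNP0270237.2)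
Conditions: (+)-camphor-10-sulfonic acid (10 mol%), CH2Cl2, −20 → 0 °C; NaHCO3 quench
Reagents that add atoms: none
Why: Acid-catalysed intramolecular epoxide opening in the 7-endo mode, in which the hydroxymethyl group on the olefin attacks the tertiary epoxide carbon (the more cationic C–O bond, whereas the 6-exo path needs backside attack at a secondary carbon flanked by a quaternary centre) with inversion to give the S tertiary ether, while the R carbinol carbon keeps its oxygen and configuration.

**Compound list**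
1 | 5-chloropent-1-yne | C#CCCCCl | starting material
2 | bromoethene (vinyl bromide) | C=CBr | starting material
3 | (E)-(5-chloro-2-methylpent-1-en-1-yl)dimethylalumane | C[Al](C)/C=C(\C)CCCCl | intermediate
4 | (E)-7-chloro-4-methylhepta-1,3-diene | C=C/C=C(\C)CCCCl | intermediate
5 | tert-butyl (S)-lactate | C[C@H](O)C(=O)OC(C)(C)C | starting material
6 | tert-butyl (S)-2-{[(trifluoromethyl)sulfonyl]oxy}propanoate | C[C@H](OS(=O)(=O)C(F)(F)F)C(=O)OC(C)(C)C | intermediate
7 | (E)-(4-methylhepta-4,6-dien-1-yl)magnesium chloride | Cl[Mg]CCC/C(C)=C/C=C | intermediate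
8 | tert-butyl (2S,6E)-2,6-dimethylnona-6,8-dienoate | C[C@@H](CCC/C(C)=C/C=C)C(=O)OC(C)(C)C | intermediate
9 | trimethylsilyl (2S,6E)-2,6-dimethylnona-6,8-dienoate | C[C@@H](CCC/C(C)=C/C=C)C(=O)O[Si](C)(C)C | intermediate
10 | (2S,6E)-2,6-dimethylnona-6,8-dienoyl chloride | C[C@@H](CCC/C(C)=C/C=C)C(=O)Cl | intermediate
11 | (2S,6E)-N-methoxy-N,2,6-trimethylnona-6,8-dienamide | C[C@@H](CCC/C(C)=C/C=C)C(=O)N(C)OC | intermediate
12 | but-2-yne-1,4-diol | OCC#CCO | starting material
13 | cyclic sodium alkenylalanate (five-membered 1,2-oxaluminole; Al bound to the alkoxide O and to the olefinic carbon that carries the free CH2OH; two 2-methoxyethoxy ligands on Al) | [Na+].OCC1=CCO[Al-]1(OCCOC)OCCOC | intermediate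
14 | (Z)-2-iodobut-2-ene-1,4-diol | OC/C=C(\I)CO | intermediate
15 | (2S,6E)-9-(9-borabicyclo[3.3.1]nonan-9-yl)-N-methoxy-N,2,6-trimethylnon-6-enamide | C[C@@H](CCC/C(C)=C/CCB1C2CCCC1CCC2)C(=O)N(C)OC | intermediate
16 | (2S,6E,10E)-12-hydroxy-10-(hydroxymethyl)-N-methoxy-N,2,6-trimethyldodeca-6,10-dienamide | C[C@@H](CCC/C(C)=C/CC/C(CO)=C\CO)C(=O)N(C)OC | intermediate
17 | 2-methylbut-3-yn-2-ol | CC(C)(O)C#C | starting material
18 | tributyltin hydride | CCCC[SnH](CCCC)CCCC | starting material
19 | (E)-2-methyl-4-(tributylstannyl)but-3-en-2-ol | CCCC[Sn](CCCC)(CCCC)/C=C/C(C)(C)O | intermediate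
20 | lithium (E)-4-lithio-2-methylbut-3-en-2-olate | [Li]/C=C/C(C)(C)O[Li] | intermediate
21 | (3E,6S,10E,14E)-2,16-dihydroxy-14-(hydroxymethyl)-2,6,10-trimethylhexadeca-3,10,14-trien-5-one | C[C@@H](CCC/C(C)=C/CC/C(CO)=C\CO)C(=O)/C=C/C(C)(C)O | intermediate
22 | (3E,6S,10R,11R,14E)-10,11-epoxy-2,16-dihydroxy-14-(hydroxymethyl)-2,6,10-trimethylhexadeca-3,14-dien-5-one | C[C@@H](CCC[C@@]1(C)O[C@@H]1CC/C(CO)=C\CO)C(=O)/C=C/C(C)(C)O | intermediate
23 | (3E,6S)-2-hydroxy-9-[(2S,3R,6E)-3-hydroxy-6-(2-hydroxyethylidene)-2-methyloxepan-2-yl]-2,6-dimethylnon-3-en-5-one | C[C@@H](CCC[C@]1(C)OC/C(=C/CO)CC[C@H]1O)C(=O)/C=C/C(C)(C)O | target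

**Step count and risks**
Total step count: 10. Longest linear sequence: 7 steps (steps 1, 3, 4, 6, 8, 9, 10); steps 2, 5 and 7 make the three side fragments.

The three steps most likely to fail:

Step 6. 9-BBN may attack the Weinreb amide before it hydroborates the sluggish diene, and the coupling runs on an unprotected iodo-diol. The fallback carries the borane-inert tert-butyl ester through the coupling and makes the amide afterwards. It sets out from 8 (with 14): 9-BBN in THF gives the alkylborane tert-butyl (2S,6E)-9-(9-borabicyclo[3.3.1]nonan-9-yl)-2,6-dimethylnon-6-enoate F1, which is coupled with 14 under the PdCl2(dppf)/AsPh3/Cs2CO3 conditions to tert-butyl (2S,6E,10E)-12-hydroxy-10-(hydroxymethyl)-2,6-dimethyldodeca-6,10-dienoate F2. Me3SiOTf/2,6-lutidine followed by aqueous citric acid cleaves the ester to (2S,6E,10E)-12-hydroxy-10-(hydroxymethyl)-2,6-dimethyldodeca-6,10-dienoic acid F3. Amidation of F3 with MeNHOMe·HCl (EDC·HCl, HOBt, N-methylmorpholine, CH2Cl2) comes back to the route at 16.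

Step 9. The olefin bearing the two CH2OH groups may compete for the dioxirane, or the free hydroxyls may lower the selectivity. The fallback shields that olefin with bulky silyl ethers. It sets out from 21: t-BuMe2SiCl/imidazole (DMF, 0 °C) silylates only the two primary allylic hydroxyls to give (3E,6S,10E,14E)-16-[(tert-butyldimethylsilyl)oxy]-14-{[(tert-butyldimethylsilyl)oxy]methyl}-2-hydroxy-2,6,10-trimethylhexadeca-3,10,14-trien-5-one F4. Shi epoxidation under the step 9 conditions gives its (10R,11R)-10,11-epoxide F5. Bu4NF buffered with AcOH (THF, 0 °C) removes both silyl groups and comes back to the route at 22.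

Step 10. Attack at the secondary epoxide carbon (6-exo) would give a tetrahydropyran instead of the oxepane. The fallback changes the nucleophile from the free alcohol to a silyl ether and the ring closure to a Lewis-acid silyl-transfer cyclisation. It sets out from 22: Me3SiCl/imidazole (CH2Cl2, 0 °C) silylates the two primary allylic hydroxyls to give the bis(trimethylsilyl) ether (3E,6S,10R,11R,14E)-10,11-epoxy-2-hydroxy-2,6,10-trimethyl-16-[(trimethylsilyl)oxy]-14-{[(trimethylsilyl)oxy]methyl}hexadeca-3,14-dien-5-one F6. Me3SiOTf (10 mol%) with 2,6-di-tert-butyl-4-methylpyridine in CH2Cl2 at −78 °C silylates the epoxide oxygen; the weakly nucleophilic silyl-ether oxygen should then close only on the fully cationic tertiary carbon and pass its silyl group on. This gives (3E,6S)-2-hydroxy-2,6-dimethyl-9-[(2S,3R,6E)-2-methyl-3-[(trimethylsilyl)oxy]-6-{2-[(trimethylsilyl)oxy]ethylidene}oxepan-2-yl]non-3-en-5-one F7. Citric acid in MeOH removes both silyl groups and comes back to the route at 23.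

**Further compounds**
F1 | step 6 | tert-butyl (2S,6E)-9-(9-borabicyclo[3.3.1]nonan-9-yl)-2,6-dimethylnon-6-enoate | C[C@@H](CCC/C(C)=C/CCB1C2CCCC1CCC2)C(=O)OC(C)(C)C
F2 | step 6 | tert-butyl (2S,6E,10E)-12-hydroxy-10-(hydroxymethyl)-2,6-dimethyldodeca-6,10-dienoate | C[C@@H](CCC/C(C)=C/CC/C(CO)=C\CO)C(=O)OC(C)(C)C
F3 | step 6 | (2S,6E,10E)-12-hydroxy-10-(hydroxymethyl)-2,6-dimethyldodeca-6,10-dienoic acid | C[C@@H](CCC/C(C)=C/CC/C(CO)=C\CO)C(=O)O
F4 | step 9 | (3E,6S,10E,14E)-16-[(tert-butyldimethylsilyl)oxy]-14-{[(tert-butyldimethylsilyl)oxy]methyl}-2-hydroxy-2,6,10-trimethylhexadeca-3,10,14-trien-5-one | C[C@@H](CCC/C(C)=C/CC/C(CO[Si](C)(C)C(C)(C)C)=C\CO[Si](C)(C)C(C)(C)C)C(=O)/C=C/C(C)(C)O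
F5 | step 9 | (3E,6S,10R,11R,14E)-16-[(tert-butyldimethylsilyl)oxy]-14-{[(tert-butyldimethylsilyl)oxy]methyl}-10,11-epoxy-2-hydroxy-2,6,10-trimethylhexadeca-3,14-dien-5-one | C[C@@H](CCC[C@@]1(C)O[C@@H]1CC/C(CO[Si](C)(C)C(C)(C)C)=C\CO[Si](C)(C)C(C)(C)C)C(=O)/C=C/C(C)(C)O
F6 | step 10 | (3E,6S,10R,11R,14E)-10,11-epoxy-2-hydroxy-2,6,10-trimethyl-16-[(trimethylsilyl)oxy]-14-{[(trimethylsilyl)oxy]methyl}hexadeca-3,14-dien-5-one | C[C@@H](CCC[C@@]1(C)O[C@@H]1CC/C(CO[Si](C)(C)C)=C\CO[Si](C)(C)C)C(=O)/C=C/C(C)(C)O
F7 | step 10 | (3E,6S)-2-hydroxy-2,6-dimethyl-9-[(2S,3R,6E)-2-methyl-3-[(trimethylsilyl)oxy]-6-{2-[(trimethylsilyl)oxy]ethylidene}oxepan-2-yl]non-3-en-5-one | C[C@@H](CCC[C@]1(C)OC/C(=C/CO[Si](C)(C)C)CC[C@H]1O[Si](C)(C)C)C(=O)/C=C/C(C)(C)O
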